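Ring C is disconnected at O1–C2 and C3–C4. The O1–C8a–C4a–C4 unit of ring A is a latent 1-oxadiene (an ortho-quinone methide at the aldehyde oxidation level), and C2–C3 with ring B attached is a para-alkoxystyrene. One acid-catalysed three-component [4+2] reaction of a salicylaldehyde, trimethyl orthoformate and a vinylarene should therefore close ring C, form both bonds and set C2, with C4 as a temporary methoxy-bearing centre that later becomes the ketone. The precursors are 4-silyloxy-2-hydroxy-3-prenylbenzaldehyde, which already carries the C8 prenyl group and the protected O7, and 2,2-dimethyl-6-vinyl-2H-chromene, which is the complete ring B.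

Key step: step 6

Assumption: the sense of induction of the confined acid cannot be predicted, so the catalyst antipode (both available from (R)- or (S)-BINOL) that gives (2S,4S)-15 is chosen after a test reaction.

Step 1
Reactants: 1 2,4-dihydroxybenzaldehyde; 2 prenyl bromide (1-bromo-3-methylbut-2-ene)
Product: 3 2,4-dihydroxy-3-(3-methylbut-2-en-1-yl)benzaldehyde
Conditions: KOH (aq.), 0 °C to rt
Reagents that add atoms: none
Why: C-prenylation of the resorcinol-type phenoxide in water (phenoxide C-alkylation) is established for 2,4-dihydroxyaryl carbonyl compounds, because the protic medium solvates the oxygens and directs the allylic bromide to carbon, C3 between the two oxygens is the most nucleophilic ring position, and the 5-prenyl and O-prenyl isomers should be separable by chromatography.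

Step 2
Reactants: 3 2,4-dihydroxy-3-(3-methylbut-2-en-1-yl)benzaldehyde
Product: 4 2-hydroxy-3-(3-methylbut-2-en-1-yl)-4-[(triisopropylsilyl)oxy]benzaldehyde
Conditions: TIPSCl, imidazole, DMF, rt
Reagents that add atoms: triisopropylsilyl chloride, CC(C)[Si](Cl)(C(C)C)C(C)C
Why: Selective phenol silylation should occur at the free 4-OH because the 2-OH is held in a hydrogen bond to the formyl group; the bulky triisopropylsilyl ether is chosen because this oxygen is para to the carbon that becomes cationic in steps 6 and 7, where a smaller silyl group could be transferred to methanol or water, and it still comes off with buffered fluoride.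

Step 3
Reactants: 5 4-hydroxybenzaldehyde; 6 3-chloro-3-methylbut-1-yne
Product: 7 4-[(2-methylbut-3-yn-2-yl)oxy]benzaldehyde
Conditions: DBU, CuCl2·2H2O (cat.), MeCN, 0 °C to rt
Reagents that add atoms: none
Why: Copper-catalysed propargylic etherification of a phenol with a tertiary propargylic chloride is the standard entry to aryl 1,1-dimethylpropargyl ethers and should work well with this acidic phenol.

Step 4
Reactants: 7 4-[(2-methylbut-3-yn-2-yl)oxy]benzaldehyde
Product: 10 2,2-dimethyl-2H-chromene-6-carbaldehyde, via ortho-allenylphenol 8 (not isolated), via ortho-quinone methide dienone 9 (not isolated)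
Conditions: PhNEt2, 190 °C
Reagents that add atoms: none
Why: The thermal aryl propargyl ether Claisen rearrangement ([3,3]) gives allenylphenol 8 after rearomatisation, a 1,5-hydrogen shift gives dienone 9 and oxa-6π electrocyclisation closes the pyran, which is the standard synthesis of 2,2-dimethylchromenes; the para position is blocked and the two ortho positions are equivalent, so only one chromene can form.

Step 5
Reactants: 10 2,2-dimethyl-2H-chromene-6-carbaldehyde
Product: 11 6-ethenyl-2,2-dimethyl-2H-chromene
Conditions: Ph3PCH3Br, KOtBu, THF, 0 °C to rt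
Reagents that add atoms: methyltriphenylphosphonium bromide, C[P+](c1ccccc1)(c1ccccc1)c1ccccc1.[Br-]
Why: Wittig methylenation of an aromatic aldehyde with the non-stabilised ylide is reliable and touches neither the chromene alkene nor the ether; the styrene should be stored cold over a trace of BHT.

Step 6
Reactants: 4 2-hydroxy-3-(3-methylbut-2-en-1-yl)-4-[(triisopropylsilyl)oxy]benzaldehyde; 11 6-ethenyl-2,2-dimethyl-2H-chromene; 12 trimethyl orthoformate
Product: 15 (2S,4S)-2-(2,2-dimethyl-2H-chromen-6-yl)-4-methoxy-8-(3-methylbut-2-en-1-yl)-7-[(triisopropylsilyl)oxy]chromane (2,4-cis-4-methoxyflavan), via dimethyl acetal 13 (not isolated), via methoxy ortho-quinone methide 14 (not isolated)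
Conditions: confined chiral imidodiphosphorimidate (IDPi) Brønsted acid (BINOL-derived, 3,3'-aryl, N-triflyl; 5 mol %), 5 Å MS, toluene, −40 °C; then Et3N
Reagents that add atoms: none
Why: Proposed new method: the acid should convert 4 and 12 into acetal 13, which loses methanol to an oxocarbenium ion that is the O-protonated form of quinone methide 14 and stays bound through its phenol hydrogen to the chiral anion; the CH2 end of styrene 11 then attacks the methide carbon (C4), and the cation that develops at C2, stabilised by the para oxygen of ring B, collapses onto the phenol oxygen. The closest known reactions are the racemic acid-catalysed three-component synthesis of 4-alkoxychromans from salicylaldehydes, orthoformates and alkenes, asymmetric confined-acid cycloadditions of quinone methides generated from salicylaldehydes with tethered dienes, and confined-acid additions of styrenes to cationic electrophiles; the enantioselective intermolecular three-component version is not known. Ring C closes as an asynchronous inverse-electron-demand oxa-[4+2] cycloaddition, C3–C4 bonding running ahead of O1–C2. C4 is controlled by the catalyst, whose confined anion shields one face of the methide carbon, and C2 is controlled by C4 through the endo transition state, which places aryl and methoxy cis (also the more stable diequatorial arrangement), so that 4S should bring 2S with it. The step needs attack by the vinyl group only: the monosubstituted styrene alone gives a cation conjugated to a para oxygen, the chromene alkene would have to be attacked at C3 next to its quaternary carbon, and the prenyl alkene leads to a non-benzylic cation. Low temperature, low acid loading and sieves that take up methanol should preserve the silyl ether, the chelated ortho-prenylphenol and the chromene.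

Step 7
Reactants: 15 (2S,4S)-2-(2,2-dimethyl-2H-chromen-6-yl)-4-methoxy-8-(3-methylbut-2-en-1-yl)-7-[(triisopropylsilyl)oxy]chromane
Product: 16 (2S)-2-(2,2-dimethyl-2H-chromen-6-yl)-8-(3-methylbut-2-en-1-yl)-7-[(triisopropylsilyl)oxy]chroman-4-ol (both C4 epimers)
Conditions: CSA (10 mol %), THF/H2O 3:1, 0 °C to rt, dark; NaHCO3
Reagents that add atoms: water, O
Why: Acid-catalysed SN1 solvolysis of the benzylic methyl ether should be easy because the C4 cation is stabilised by O1 (ortho) and the C7 silyloxy group (para) and is captured by the large excess of water, whereas ionisation at C2 would need protonation of the much less basic aryl ether O1, so that C2 should stay intact and the C4 configuration, lost in the next step, does not matter.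

Step 8
Reactants: 16 (2S)-2-(2,2-dimethyl-2H-chromen-6-yl)-8-(3-methylbut-2-en-1-yl)-7-[(triisopropylsilyl)oxy]chroman-4-ol
Product: 17 (2S)-2-(2,2-dimethyl-2H-chromen-6-yl)-8-(3-methylbut-2-en-1-yl)-7-[(triisopropylsilyl)oxy]chroman-4-one
Conditions: Dess–Martin periodinane, CH2Cl2, 0 °C to rt
Reagents that add atoms: none
Why: Dess–Martin oxidation converts the secondary benzylic alcohol into the ketone under base-free conditions that leave the alkenes and the silyl ether alone and cannot open ring C by retro-oxa-Michael reaction, so C2 should keep its configuration.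

Step 9
Reactants: 17 (2S)-2-(2,2-dimethyl-2H-chromen-6-yl)-8-(3-methylbut-2-en-1-yl)-7-[(triisopropylsilyl)oxy]chroman-4-one
Product: 18 (2S)-2-(2,2-dimethyl-2H-chromen-6-yl)-7-hydroxy-8-(3-methylbut-2-en-1-yl)chroman-4-one
Conditions: TBAF, AcOH (1:1), THF, 0 °C to rt
Reagents that add atoms: none
Why: Fluoride desilylation of the aryl silyl ether should be fast because the phenoxide is para to the ketone, and the acetic acid buffer keeps the medium non-basic so that the flavanone cannot racemise through the ring-opened chalcone.

Compound list
1 | 2,4-dihydroxybenzaldehyde | O=Cc1ccc(O)cc1O | starting material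
2 | prenyl bromide (1-bromo-3-methylbut-2-ene) | CC(C)=CCBr | starting material
3 | 2,4-dihydroxy-3-(3-methylbut-2-en-1-yl)benzaldehyde | CC(C)=CCc1c(O)ccc(C=O)c1O | intermediate
4 | 2-hydroxy-3-(3-methylbut-2-en-1-yl)-4-[(triisopropylsilyl)oxy]benzaldehyde | CC(C)=CCc1c(O[Si](C(C)C)(C(C)C)C(C)C)ccc(C=O)c1O | intermediate
5 | 4-hydroxybenzaldehyde | O=Cc1ccc(O)cc1 | starting material
6 | 3-chloro-3-methylbut-1-yne | CC(C)(Cl)C#C | starting material
7 | 4-[(2-methylbut-3-yn-2-yl)oxy]benzaldehyde | O=Cc1ccc(OC(C)(C)C#C)cc1 | intermediate
8 | 4-hydroxy-3-(3-methylbuta-1,2-dien-1-yl)benzaldehyde (ortho-allenylphenol, formed in situ) | O=Cc1ccc(O)c(C=C=C(C)C)c1 | intermediate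
9 | 3-(3-methylbut-2-en-1-ylidene)-4-oxocyclohexa-1,5-diene-1-carbaldehyde (ortho-quinone methide dienone, formed in situ) | O=CC1=CC(=CC=C(C)C)C(=O)C=C1 | intermediate
10 | 2,2-dimethyl-2H-chromene-6-carbaldehyde | O=Cc1ccc2c(c1)C=CC(C)(C)O2 | intermediate
11 | 6-ethenyl-2,2-dimethyl-2H-chromene | C=Cc1ccc2c(c1)C=CC(C)(C)O2 | intermediate
12 | trimethyl orthoformate | COC(OC)OC | starting material
13 | 6-(dimethoxymethyl)-2-(3-methylbut-2-en-1-yl)-3-[(triisopropylsilyl)oxy]phenol (dimethyl acetal, formed in situ) | COC(OC)c1ccc(O[Si](C(C)C)(C(C)C)C(C)C)c(CC=C(C)C)c1O | intermediate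
14 | 6-(methoxymethylidene)-2-(3-methylbut-2-en-1-yl)-3-[(triisopropylsilyl)oxy]cyclohexa-2,4-dien-1-one (methoxy ortho-quinone methide, formed in situ) | COC=C1C=CC(O[Si](C(C)C)(C(C)C)C(C)C)=C(CC=C(C)C)C1=O | intermediate
15 | (2S,4S)-2-(2,2-dimethyl-2H-chromen-6-yl)-4-methoxy-8-(3-methylbut-2-en-1-yl)-7-[(triisopropylsilyl)oxy]chromane (2,4-cis) | CC(C)=CCc1c(O[Si](C(C)C)(C(C)C)C(C)C)ccc2c1O[C@H](c1ccc3c(c1)C=CC(C)(C)O3)C[C@@H]2OC | intermediate
16 | (2S)-2-(2,2-dimethyl-2H-chromen-6-yl)-8-(3-methylbut-2-en-1-yl)-7-[(triisopropylsilyl)oxy]chroman-4-ol (C4 epimers) | CC(C)=CCc1c(O[Si](C(C)C)(C(C)C)C(C)C)ccc2c1O[C@H](c1ccc3c(c1)C=CC(C)(C)O3)CC2O | intermediate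
17 | (2S)-2-(2,2-dimethyl-2H-chromen-6-yl)-8-(3-methylbut-2-en-1-yl)-7-[(triisopropylsilyl)oxy]chroman-4-one | CC(C)=CCc1c(O[Si](C(C)C)(C(C)C)C(C)C)ccc2c1O[C@H](c1ccc3c(c1)C=CC(C)(C)O3)CC2=O | intermediate
18 | (2S)-2-(2,2-dimethyl-2H-chromen-6-yl)-7-hydroxy-8-(3-methylbut-2-en-1-yl)chroman-4-one | CC(C)=CCc1c(O)ccc2c1O[C@H](c1ccc3c(c1)C=CC(C)(C)O3)CC2=O | target

Total step count: 9. Longest linear sequence: 7 steps (steps 3 to 9, from 4-hydroxybenzaldehyde).

Steps most likely to fail

Step 6 (Proposed new method). What may go wrong:
- poor facial discrimination at the methide carbon;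
- loss of the cis relay through reversible ionisation at C2;
- acid-induced cyclisation of the ortho-prenylphenol or oligomerisation of the styrene.

Fallback, by known chemistry, closing ring C by oxa-Michael addition instead of cycloaddition: it sets out from aldehydes 4 and 10 and returns at flavanone 17. Aldehyde 4 would be added to an excess of the lithium enolate of tert-butyl acetate (LDA, THF, −78 °C, aldol addition) to give the β-hydroxy ester F1. MnO2 in CH2Cl2 would oxidise this benzylic alcohol to the β-keto ester F2. Knoevenagel condensation of F2 with 10 (piperidine, AcOH, toluene, sieves) would give the alkylidene β-keto ester F3. A bifunctional cinchona-alkaloid thiourea (the pseudo-enantiomer that leads to 2S) in toluene at low temperature would cyclise F3 by enantioselective intramolecular oxa-Michael addition to the tert-butyl 4-oxoflavan-3-carboxylate F4. Catalytic TsOH in warm toluene would then remove isobutene and CO2 to give 17, which rejoins the route before step 9.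

Step 7. What may go wrong:
- proton loss from the C4 cation toward a flav-3-ene;
- ionisation at C2 with erosion of enantiopurity;
- desilylation of the quinoid cation by water.

Fallback, oxidative instead of solvolytic: it sets out from 15 and returns at 17, so it also replaces step 8, and it makes no compound outside the list (F0). DDQ in CH2Cl2/pH 7 buffer at 0 °C should abstract hydride from C4–H, the most electron-rich benzylic ether position. Water would add to the methoxy-stabilised cation and the hemiketal would collapse to the ketone and methanol, without any cation at C2.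

Step 1. What may go wrong: poor regioselectivity (competing C5- and O-alkylation and double alkylation).

Fallback, Claisen delivery of the prenyl group: it sets out from 1 and 6 and returns at 3. Selective etherification of the non-chelated 4-OH of 1 with 6 (DBU, CuCl2 cat., MeCN) would give 2-hydroxy-4-[(2-methylbut-3-yn-2-yl)oxy]benzaldehyde F5. Lindlar semi-hydrogenation (H2, Pd/CaCO3/Pb, quinoline, EtOAc) would give the 1,1-dimethylallyl ether F6. Heating F6 in PhNEt2 (about 150 °C) should trigger an aromatic Claisen rearrangement with allylic transposition that places a prenyl group at C3, the ortho position favoured by the bond fixation of the hydrogen-bonded chelate, to give 3.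

Further compounds
F1 | step 6 | tert-butyl 3-hydroxy-3-{2-hydroxy-3-(3-methylbut-2-en-1-yl)-4-[(triisopropylsilyl)oxy]phenyl}propanoate (racemic) | CC(C)=CCc1c(O[Si](C(C)C)(C(C)C)C(C)C)ccc(C(O)CC(=O)OC(C)(C)C)c1O
F2 | step 6 | tert-butyl 3-{2-hydroxy-3-(3-methylbut-2-en-1-yl)-4-[(triisopropylsilyl)oxy]phenyl}-3-oxopropanoate | CC(C)=CCc1c(O[Si](C(C)C)(C(C)C)C(C)C)ccc(C(=O)CC(=O)OC(C)(C)C)c1O
F3 | step 6 | tert-butyl 3-(2,2-dimethyl-2H-chromen-6-yl)-2-{2-hydroxy-3-(3-methylbut-2-en-1-yl)-4-[(triisopropylsilyl)oxy]benzoyl}prop-2-enoate (E/Z mixture) | CC(C)=CCc1c(O[Si](C(C)C)(C(C)C)C(C)C)ccc(C(=O)C(=Cc2ccc3c(c2)C=CC(C)(C)O3)C(=O)OC(C)(C)C)c1O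
F4 | step 6 | tert-butyl (2S)-2-(2,2-dimethyl-2H-chromen-6-yl)-8-(3-methylbut-2-en-1-yl)-4-oxo-7-[(triisopropylsilyl)oxy]chromane-3-carboxylate (C3 epimers) | CC(C)=CCc1c(O[Si](C(C)C)(C(C)C)C(C)C)ccc2c1O[C@H](c1ccc3c(c1)C=CC(C)(C)O3)C(C(=O)OC(C)(C)C)C2=O
F0 | step 7 | none | none
F5 | step 1 | 2-hydroxy-4-[(2-methylbut-3-yn-2-yl)oxy]benzaldehyde | O=Cc1ccc(OC(C)(C)C#C)cc1O
F6 | step 1 | 2-hydroxy-4-[(2-methylbut-3-en-2-yl)oxy]benzaldehyde | O=Cc1ccc(OC(C)(C)C=C)cc1O
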